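The trap in these readings was to take the J column for dissolved chain, since it counts the crystals L as well, and I wrote this note with that in mind for whoever took over the flask at 3.0 min.

| flask | E | Q | G | remark | time |
|---|---|---|---|---|---|
| green | 0.014 M | 0.10 mM | 1 mM | run made earlier |  |
| ochre | 0.022 M | 0.10 mM | 1 mM | run made earlier |  |
| teal | 0.010 M | 0.10 mM | 1.5 mM | run made earlier |  |
| flask | 0.010 M | 0.100 mM | 1.0 mM |  | 3.0 min |

| run | time / min | J / % | L / % |
|---|---|---|---|
| green | 0.333 | 1 | 2 |
| green | 0.833 | 3 | 0 |
| green | 1.50 | 12 | 0 |
| green | 2.50 | 16 | 0 |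
| green | 4.00 | 27 | 0 |
| ochre | 0.333 | 2 | 1 |
| ochre | 0.833 | 4 | 1 |
| ochre | 1.50 | 12 | 0 |
| ochre | 2.50 | 18 | 1 |
| ochre | 4.00 | 26 | 8 |
| teal | 0.250 | 3 | 0 |
| teal | 0.500 | 6 | 0 |
| teal | 1.00 | 11 | 0 |
| teal | 2.00 | 18 | 2 |
| teal | 4.00 | 34 | 0 |

(each reading ± 1.5 percentage points)
- amounts and yields of J count L too
- given per volume of solution although it is solid: L
- how much J and L together there is at 3.0 min, in percent of the E charged
- concentration of J in solution at 3.0 min, in percent of saturation

In the ochre run at 4.00 min I took L, 8% against a scatter of 1.5 percentage points, from the J reading of 26%, which left 3.96 mM in solution as my reading of the solubility limit. Dividing it by the E charged in the flask gave the threshold conversion, the share of the charge at which crystals should begin, 39.6%. Green and ochre, with equal G and Q but different E, read 16% and 18% at 2.50 min, so I read the flask between the green points and expected 19.7% converted, below the threshold, which is 49.7% of saturation and means a clear solution. I asked my successor to leave G alone, since teal, with 1.5 mM of G and also less E than green, had reached 34% at 4.00 min against 27% for green, while green and ochre, apart in E, read 27% and 26% at that time.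

The forecast stood a little higher, at 21% (18% to 25%) and 55% of saturation (43% to 72%), holding that “The flask stays below saturation”.

The flask gave 18.6% and 51.8% of saturation, with L at 0%, under this scheme:

    E + G → Z + J (k = 0.970 L mol⁻¹ s⁻¹)
    E + Z → J + Z, rate k2*[Z]*[E] (k = 1.40 L mol⁻¹ s⁻¹)
    Z + Q → X (k = 13.0 L mol⁻¹ s⁻¹)
    L ⇌ J, rate k4*(cs4 - [J]) while solid is left; crystals form when [J] > cs4 (solubility = 3.60 mM, k = 0.400 s⁻¹)

That conversion is 47.0% of my threshold. The same flask read at 12 min stood past the threshold at 58.5%, so subtracting the threshold gave 19 points as my reckoning of the crystals, and L stood at 22.3%.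

(Readings and results were generated by integration on assumed constants; scatter was added.)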